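## The problem

Numbering used throughout: the chroman is O1, C2, C3, C4, C4a, C5–C8, C8a. The benzotropolone is C1'–C4' (benzo carbons), C4a', C5' (carbonyl), C6' (hydroxyl), C7', C8' (bears the chroman), C9', C9a'.

- The target is a 2,3-cis flavan-3-ol, (2R,3R), in which ring B is a 2',3',4',6'-tetrahydroxy-5'-oxobenzocycloheptene joined through C8' to C2.
- The hard part of the skeleton is the benzo-fused seven-membered ring. It needs vicinal oxygen on C5' and C6', a third oxygen peri to the carbonyl on C4', and a chiral sp3 substituent on C8'. Oxidative pyrogallol–catechol couplings do not place such a substituent there selectively.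
- C2 and C3 are the only stereocentres, and nothing in the flat benzotropolone can control them. They have to be set in the chroman fragment, where an epoxide-derived C3 can define C2 through one invertive substitution.
- C2 is an ether carbon next to an unsaturated ring and must not be exposed to strong Lewis acids or bases once the ring system is complete.
- The pyrogallol and tropolone hydroxyls oxidise and chelate easily. They should travel as ethers and be released together under neutral conditions, and the tropolone should arise without an oxidant.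
- The enabling feature is the seven-membered ring itself. C5'(O), C6', C9' and the fusion carbons C4a'/C9a' are the carbon frame of a 2-benzopyrylium-4-olate whose dipole is C6'–O–C9'. C7'–C8' is a two-carbon unit that can be an alkyne already carrying the chroman on C8'.
- Cycloaddition followed by opening of the oxygen bridge leaves the bridge oxygen on C6' as the tropolone hydroxyl, at the correct oxidation level.

## Retrosynthesis

**23 to 22 (six O–benzyl bonds).** All six hydroxyls other than the one on C6' are carried as benzyl ethers, so the last step is one hydrogenolysis. Methyl ethers would need boron halides, which endanger C2. Phenolic silyl ethers would not survive the fragment syntheses. The C3 oxygen is benzylated as well, so no separate deprotection is needed.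

**22 to 21 (reconnect O from C6' to C9').** The tropolone is an isomer of the 6',9'-oxygen-bridged benzocycloheptadienone 21. The forward step only has to ionise the C9'–O bond, which is benzylic, allylic and para to the C3' ether oxygen, and then remove the C6' proton. No redox step is involved and both bridgehead epimers of 21 converge.

**21 to 19 plus 9 (cut C6'–C7', C8'–C9' and O–C6').** This is the central cut.
- It gives two fragments of similar size: the achiral formyl diazoketone 19 and the alkyne 9, which carries both stereocentres.
- The reactive form of 19 is the ylide 20.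
- Cutting C7'=C8' alone, or inserting C6' into a naphthalene, leaves a ring at the wrong oxidation level and a harder precursor.
- The forward reaction must form the ylide faster than the metal carbene is diverted, and must add the alkyne with its unsubstituted carbon on C6'.

**9 to 8 to 7 (protecting-group changes).** The alkyne is kept as its trimethylsilyl derivative until the C3 hydroxyl has been benzylated under basic conditions. Desilylation then gives 9.

**7 to 6 (cut C4–C4a).** Ring C is closed by attack of the phloroglucinol-type ring on the terminal carbon of an epoxide.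
- The two positions ortho to the ether oxygen are equivalent, so there is no regiochemical question on the arene.
- C4 is not stereogenic, and the C3–O bond is not touched.
- Closing O1–C2 last instead would need two differentiated phenols.

**6 to 4 plus 5 (cut O1–C2).** A Mitsunobu etherification of the propargylic alcohol 4 with the symmetrical phenol 5 forms this bond with inversion. The erythro epoxy alcohol thereby becomes the threo ether that closes to the cis chroman. A propargylic carbinol is a good substrate for clean SN2 displacement.

**4 to 3 to 1 plus 2.** The epoxide oxygen is introduced by a Sharpless kinetic resolution of the racemic enynol 3. This selects the carbinol configuration and sets the epoxide carbon in one operation. 3 is one Grignard addition away from aldehyde 1 and vinylmagnesium bromide 2.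

**19 to 18 to 16 (aldehyde unmasking, then C=N2).** The diazo group is installed on the methyl ketone 16 by detrifluoroacetylative diazo transfer through 17. The aldehyde is masked as a dimethyl acetal during this step because a free ortho formyl group would undergo aldol closure with the enolate. Acylating diazomethane with an acid chloride is avoided: ortho-formyl benzoic acids exist as hydroxyphthalides and give pseudo-chlorides.

**16 to 13 plus 14 (cut C4a'–C5').** The aryllithium 15, from bromide 13, is acylated with the Weinreb amide 14. The two ortho substituents hinder a benzoyl electrophile but do not hinder this polarity.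

**13 to 12 to 11 to 10.** Acetal formation, bromination and benzylation lead back to 3,4,5-trihydroxybenzaldehyde 10. The only free ring positions of 11 are equivalent and activated by the ether oxygens, so bromination is unambiguous. The aldehyde carbon of 10 becomes C9'.

## Roads not taken

**Alternative 1: oxa-Michael–aldol chromene annulation.**
- Cut: O1–C2 and C3–C4 of ring C.
- Forward step: the salicylaldehyde A2 and the benzotropolonyl enal A3 are joined under a diarylprolinol silyl ether catalyst to give the 2H-chromene-3-carbaldehyde A1.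
- Merits: C2 is set by a catalyst and no material is lost in a resolution. On that count it is better than the chosen plan, which discards half of 3. Against this, 3 is a one-step compound from cheap reagents, and the resolution fixes both ring C stereocentres at once.
- Weak points:
  - A3 already contains the whole benzotropolone with a three-carbon chain on C8', so the main problem is moved, not solved.
  - The tropone ring of A3 is a competing acceptor, and the extended conjugation lowers the reactivity of the iminium ion.
  - 2-Substituted 2H-chromenes can lose configuration by reversible ring opening.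
  - C3 of A1 carries a formyl carbon where the target has oxygen. This requires a cis-selective alkene reduction, a Baeyer–Villiger-type oxygen insertion with peracid next to an electron-rich ring A and a tropolone, and a hydrolysis.
- Comparison: the chosen plan obtains the C3 oxygen and the cis relationship from one epoxy alcohol and needs no oxidation after the rings are joined.

**Alternative 2: ring-closing metathesis.**
- Cut: C7'=C8'.
- Forward step: the diene A5 is closed with the second-generation Grubbs catalyst to the dihydrobenzocycloheptenone A4.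
- Merits: there is no orientation question and the ring closure is predictable. Here it is better than the chosen plan, whose cycloaddition has to be regioselective. The chosen plan answers with a dipole whose polarisation is well understood and a product at the right oxidation level.
- Weak points:
  - The new alkene is trisubstituted and is formed from a 1,1-disubstituted olefin flanked by the branched C2, which makes the closure slow.
  - Hydride species derived from the catalyst could move the exocyclic double bond toward C2 and erase that stereocentre.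
  - A4 still needs desilylation, oxidation at C6' and tautomerisation through a sensitive 1,2-dione.
  - A5 requires a separate construction of the C2–C8' bond to a 1,1-disubstituted alkene.
- Comparison: the route is longer on both sides of the key step.

**Alternative 3: one-carbon ring expansion of a naphthalene.**
- Cut: C5'–C6' and C6'–C7', with C6' inserted.
- Forward step: dichlorocarbene adds to the methoxy-bearing bond of the naphthyl flavan A7, and the cyclopropane opens to the 6'-chlorobenzotropone A6.
- Merits: A7 is accessible by standard flavan-3-ol chemistry, the reagents are cheap, and the substitution pattern of the seven-membered ring cannot come out reversed. That is an advantage over a cycloaddition. The chosen plan offsets it by forming the ring under neutral catalysis with an oxygen already on C6'.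
- Weak points:
  - Dichlorocarbene is unselective. Ring A and the trialkoxy ring are more electron-rich than the bond to be expanded, so Reimer–Tiemann-type attack and wrong-site cyclopropanation compete.
  - The carbene sources need strong base or heat, with C2 in place.
  - A6 is a chlorotropone. Replacing chloride by hydroxide on halotropones is troubled by cine substitution and ring contraction, so the tropolone is still two uncertain steps away.

Key step: step 13

Assumption: the two tautomers of the tropolone are treated as one compound, drawn as the 5'-oxo-6'-hydroxy form. Cycloadduct 21 is carried as the pair of bridgehead epimers.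

## Route

Step 1
Reactants: 1 3-(trimethylsilyl)propynal; 2 vinylmagnesium bromide
Product: 3 racemic 5-(trimethylsilyl)pent-1-en-4-yn-3-ol
Conditions: THF, −78 → 0 °C; aq. NH4Cl
Reagents that add atoms: none
Why: Grignard 1,2-addition to an ynal; at low temperature the hard vinyl nucleophile adds to the carbonyl and not to the alkyne, and the racemic carbinol is resolved in step 2.

Step 2
Reactants: 3 racemic 5-(trimethylsilyl)pent-1-en-4-yn-3-ol
Product: 4 (2R,3S)-1,2-epoxy-5-(trimethylsilyl)pent-4-yn-3-ol (erythro)
Conditions: Ti(OiPr)4 (0.2 equiv), L-(+)-diisopropyl tartrate (0.25 equiv), t-BuOOH (0.45 equiv), 4 Å MS, CH2Cl2, −20 °C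
Reagents that add atoms: tert-butyl hydroperoxide, CC(C)(C)OO
Why: Sharpless kinetic resolution of a secondary allylic alcohol; with the L-(+)-tartrate the (R)-enynol should be epoxidised fast and anti to the carbinol substituent, which sets the epoxide carbon as R and selects the carbinol that becomes S in 4. The slow (S)-enantiomer of 3 stays behind and is separated; the alkyne is inert to the titanium peroxide.

Step 3
Reactants: 4 (2R,3S)-1,2-epoxy-5-(trimethylsilyl)pent-4-yn-3-ol; 5 3,5-bis(benzyloxy)phenol
Product: 6 (2R)-2-[(1R)-1-[3,5-bis(benzyloxy)phenoxy]-3-(trimethylsilyl)prop-2-yn-1-yl]oxirane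
Conditions: PPh3, DIAD, toluene, 0 °C → rt
Reagents that add atoms: none
Why: Mitsunobu etherification; the phenol displaces the activated propargylic oxygen by SN2 with inversion, so the future C2 becomes R, and the silyl group blocks SN2' attack at the alkyne terminus. The epoxide is not touched under these neutral conditions.

Step 4
Reactants: 6 (2R)-2-[(1R)-1-[3,5-bis(benzyloxy)phenoxy]-3-(trimethylsilyl)prop-2-yn-1-yl]oxirane
Product: 7 (2R,3R)-5,7-bis(benzyloxy)-2-[(trimethylsilyl)ethynyl]chroman-3-ol (2,3-cis)
Conditions: BF3·OEt2 (0.3 equiv), CH2Cl2, −78 → −30 °C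
Reagents that add atoms: none
Why: Intramolecular Friedel–Crafts epoxide–arene cyclisation of an aryl glycidyl ether; the position ortho to the ether oxygen attacks the terminal epoxide carbon (six-membered closure), which is less hindered than the internal carbon, itself deactivated by the neighbouring aryloxy group. No stereocentre is formed and the C3–O bond is not broken, so the threo ether gives the cis chromanol.

Step 5
Reactants: 7 (2R,3R)-5,7-bis(benzyloxy)-2-[(trimethylsilyl)ethynyl]chroman-3-ol
Product: 8 (2R,3R)-3,5,7-tris(benzyloxy)-2-[(trimethylsilyl)ethynyl]chroman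
Conditions: NaH, BnBr, n-Bu4NI (cat.), THF/DMF, 0 °C → rt
Reagents that add atoms: benzyl bromide, BrCc1ccccc1
Why: Williamson etherification of the secondary alkoxide; the silyl group keeps the alkyne from being deprotonated and benzylated, and C2–H is far too weakly acidic to epimerise.

Step 6
Reactants: 8 (2R,3R)-3,5,7-tris(benzyloxy)-2-[(trimethylsilyl)ethynyl]chroman
Product: 9 (2R,3R)-3,5,7-tris(benzyloxy)-2-ethynylchroman
Conditions: K2CO3 (cat.), MeOH/THF, rt
Reagents that add atoms: none
Why: Methanolysis of the alkynyl C–Si bond, a standard protodesilylation that leaves benzyl ethers and both stereocentres alone.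

Step 7
Reactants: 10 3,4,5-trihydroxybenzaldehyde
Product: 11 3,4,5-tris(benzyloxy)benzaldehyde
Conditions: BnBr, K2CO3, DMF, 60 °C, under N2
Reagents that add atoms: benzyl bromide, BrCc1ccccc1
Why: Threefold Williamson O-benzylation of the phenols; exclusion of air protects the pyrogallol until it is fully etherified.

Step 8
Reactants: 11 3,4,5-tris(benzyloxy)benzaldehyde
Product: 12 2-bromo-3,4,5-tris(benzyloxy)benzaldehyde
Conditions: NBS, MeCN, 0 °C → rt, dark
Reagents that add atoms: N-bromosuccinimide, O=C1CCC(=O)N1Br
Why: Electrophilic aromatic bromination; the two free positions are equivalent and each is ortho and para to an ether oxygen, so a single monobromide is expected, and polar conditions in the dark avoid benzylic radical bromination.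

Step 9
Reactants: 12 2-bromo-3,4,5-tris(benzyloxy)benzaldehyde
Product: 13 1,2,3-tris(benzyloxy)-4-bromo-5-(dimethoxymethyl)benzene
Conditions: HC(OMe)3, MeOH, p-TsOH·H2O (cat.), 50 °C; Et3N quench
Reagents that add atoms: trimethyl orthoformate, COC(OC)OC
Why: Acid-catalysed acetalisation driven by the orthoformate; the dimethyl acetal survives the organolithium and enolate steps and can be removed under the mildest acid.

Step 10
Reactants: 13 1,2,3-tris(benzyloxy)-4-bromo-5-(dimethoxymethyl)benzene; 14 N-methoxy-N-methylacetamide
Product: 16 1-[2,3,4-tris(benzyloxy)-6-(dimethoxymethyl)phenyl]ethanone, via aryllithium 15 (not isolated)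
Conditions: n-BuLi, THF, −78 °C; then 14, −78 → 0 °C; aq. NH4Cl
Reagents that add atoms: none
Why: Bromine–lithium exchange followed by Weinreb ketone synthesis; exchange at −78 °C is faster than benzylic deprotonation, and the chelated tetrahedral adduct prevents a second addition.

Step 11
Reactants: 16 1-[2,3,4-tris(benzyloxy)-6-(dimethoxymethyl)phenyl]ethanone
Product: 18 2-diazo-1-[2,3,4-tris(benzyloxy)-6-(dimethoxymethyl)phenyl]ethanone, via trifluoroacetyl diketone 17 (not isolated)
Conditions: LiN(SiMe3)2, THF, −78 °C; CF3CO2CH2CF3; pH 5 buffer work-up; then MsN3, Et3N, H2O (1 equiv), MeCN, rt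
Reagents that add atoms: methanesulfonyl azide, CS(=O)(=O)N=[N+]=[N-]; 2,2,2-trifluoroethyl trifluoroacetate, O=C(OCC(F)(F)F)C(F)(F)F (its atoms stay only in intermediate 17)
Why: Detrifluoroacetylative Regitz-type diazo transfer; the methyl ketone enolate is trifluoroacetylated and the activated diketone transfers the diazo group with loss of the trifluoroacetyl unit. The method suits aryl methyl ketones, and the two ortho substituents do not hinder chemistry at the methyl group.

Step 12
Reactants: 18 2-diazo-1-[2,3,4-tris(benzyloxy)-6-(dimethoxymethyl)phenyl]ethanone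
Product: 19 2-diazo-1-[2,3,4-tris(benzyloxy)-6-formylphenyl]ethanone
Conditions: pyridinium p-toluenesulfonate (cat.), acetone/H2O, rt; used promptly
Reagents that add atoms: water, O
Why: Mild acid-catalysed acetal hydrolysis; a benzaldehyde dimethyl acetal ionises far more readily than an aryl diazomethyl ketone is protonated at carbon by a pyridinium acid, so the diazo group should survive.

Step 13
Reactants: 19 2-diazo-1-[2,3,4-tris(benzyloxy)-6-formylphenyl]ethanone; 9 (2R,3R)-3,5,7-tris(benzyloxy)-2-ethynylchroman
Product: 21 (2R,3R)-3,5,7-tris(benzyloxy)-2-[2,3,4-tris(benzyloxy)-5-oxo-6,9-dihydro-5H-6,9-epoxybenzo[7]annulen-8-yl]chroman (both bridgehead epimers), via benzopyrylium olate ylide 20 (not isolated)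
Conditions: Rh2(OAc)4 (2 mol%), CH2Cl2, 40 °C, slow addition of 19 (1.5 equiv) to 9 and catalyst
Reagents that add atoms: none
Why: Rh2(OAc)4 expels nitrogen from 19 to give a metal-bound carbene at C6'; the in-plane lone pair of the ortho formyl oxygen attacks this carbon, closing the six-membered oxacycle (O–C6' bond) and releasing the catalyst as the aromatic carbonyl ylide 20. The closest known reaction type is the tandem rhodium-carbene cyclisation–cycloaddition of ortho-acyl aryl diazomethyl ketones with alkynes, a relative of the [5+2] additions of 3-oxidopyryliums. The dipole C6'–O–C9' then adds suprafacially and in concert across C7'≡C8' of 9, forming C6'–C7' and C8'–C9'; this closes the seven-membered carbocycle together with the 2,5-dihydrofuran ring spanned by the oxygen bridge. The two new bridgehead centres are necessarily cis on the bridge; their sense relative to C2 and C3 is not controlled and need not be, because both are destroyed in step 14. C2 and C3 see neither acid nor base. The step needs one orientation: the unsubstituted alkyne carbon must bond to C6', which is the enolate-like terminus with the larger HOMO coefficient, as in oxidopyrylium additions to monosubstituted partners, which place their substituent next to the bridgehead remote from the carbonyl. It also needs ylide formation to outrun attack of the carbene on the peri benzyloxy oxygen of C4'; a six-membered closure onto a carbonyl oxygen that gives an aromatic betaine should win, and slow addition keeps the carbene concentration low while the alkyne is present from the start.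

Step 14
Reactants: 21 oxygen-bridged cycloadduct (both bridgehead epimers)
Product: 22 (2R,3R)-3,5,7-tris(benzyloxy)-2-[2,3,4-tris(benzyloxy)-6-hydroxy-5-oxo-5H-benzo[7]annulen-8-yl]chroman
Conditions: CF3CO2H, CH2Cl2, 0 °C, dilute
Reagents that add atoms: none
Why: Acid-promoted opening of the oxygen bridge; the C9'–O bond ionises to a cation that is benzylic, allylic and para to the C3' ether oxygen, and loss of the C6' proton gives the hydroxytropone with no change of oxidation level, so both epimers converge. The C2–O1 bond should hold because the ring next to C2 is electron-poor, and benzyl ethers tolerate this acid at 0 °C.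

Step 15
Reactants: 22 (2R,3R)-3,5,7-tris(benzyloxy)-2-[2,3,4-tris(benzyloxy)-6-hydroxy-5-oxo-5H-benzo[7]annulen-8-yl]chroman
Product: 23 (2R,3R)-2-(2,3,4,6-tetrahydroxy-5-oxo-5H-benzo[7]annulen-8-yl)chroman-3,5,7-triol (target)
Conditions: H2 (1 atm), Pd(OH)2/C, THF/MeOH, rt; filtration under argon
Reagents that add atoms: none
Why: Catalytic hydrogenolysis of five aryl benzyl ethers and one alkyl benzyl ether under neutral conditions; benzyl ethers of flavan-3-ols and of hydroxytropolones are normally cleaved faster than the rings are reduced, and neither stereocentre is involved.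

## Compound list

1 | 3-(trimethylsilyl)propynal | C[Si](C)(C)C#CC=O | starting material
2 | vinylmagnesium bromide | C=C[Mg]Br | starting material
3 | racemic 5-(trimethylsilyl)pent-1-en-4-yn-3-ol | C=CC(O)C#C[Si](C)(C)C | intermediate
4 | (2R,3S)-1,2-epoxy-5-(trimethylsilyl)pent-4-yn-3-ol | C[Si](C)(C)C#C[C@H](O)[C@H]1CO1 | intermediate
5 | 3,5-bis(benzyloxy)phenol | Oc1cc(OCc2ccccc2)cc(OCc2ccccc2)c1 | starting material
6 | (2R)-2-[(1R)-1-[3,5-bis(benzyloxy)phenoxy]-3-(trimethylsilyl)prop-2-yn-1-yl]oxirane | C[Si](C)(C)C#C[C@@H](Oc1cc(OCc2ccccc2)cc(OCc2ccccc2)c1)[C@H]1CO1 | intermediate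
7 | (2R,3R)-5,7-bis(benzyloxy)-2-[(trimethylsilyl)ethynyl]chroman-3-ol | C[Si](C)(C)C#C[C@H]1Oc2cc(OCc3ccccc3)cc(OCc3ccccc3)c2C[C@H]1O | intermediate
8 | (2R,3R)-3,5,7-tris(benzyloxy)-2-[(trimethylsilyl)ethynyl]chroman | C[Si](C)(C)C#C[C@H]1Oc2cc(OCc3ccccc3)cc(OCc3ccccc3)c2C[C@H]1OCc1ccccc1 | intermediate
9 | (2R,3R)-3,5,7-tris(benzyloxy)-2-ethynylchroman | C#C[C@H]1Oc2cc(OCc3ccccc3)cc(OCc3ccccc3)c2C[C@H]1OCc1ccccc1 | intermediate
10 | 3,4,5-trihydroxybenzaldehyde | O=Cc1cc(O)c(O)c(O)c1 | starting material
11 | 3,4,5-tris(benzyloxy)benzaldehyde | O=Cc1cc(OCc2ccccc2)c(OCc2ccccc2)c(OCc2ccccc2)c1 | intermediate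
12 | 2-bromo-3,4,5-tris(benzyloxy)benzaldehyde | O=Cc1cc(OCc2ccccc2)c(OCc2ccccc2)c(OCc2ccccc2)c1Br | intermediate
13 | 1,2,3-tris(benzyloxy)-4-bromo-5-(dimethoxymethyl)benzene | COC(OC)c1cc(OCc2ccccc2)c(OCc2ccccc2)c(OCc2ccccc2)c1Br | intermediate
14 | N-methoxy-N-methylacetamide | CC(=O)N(C)OC | starting material
15 | [2,3,4-tris(benzyloxy)-6-(dimethoxymethyl)phenyl]lithium | [Li]c1c(C(OC)OC)cc(OCc2ccccc2)c(OCc2ccccc2)c1OCc1ccccc1 | intermediate
16 | 1-[2,3,4-tris(benzyloxy)-6-(dimethoxymethyl)phenyl]ethanone | CC(=O)c1c(C(OC)OC)cc(OCc2ccccc2)c(OCc2ccccc2)c1OCc1ccccc1 | intermediate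
17 | 4,4,4-trifluoro-1-[2,3,4-tris(benzyloxy)-6-(dimethoxymethyl)phenyl]butane-1,3-dione | O=C(CC(=O)C(F)(F)F)c1c(C(OC)OC)cc(OCc2ccccc2)c(OCc2ccccc2)c1OCc1ccccc1 | intermediate
18 | 2-diazo-1-[2,3,4-tris(benzyloxy)-6-(dimethoxymethyl)phenyl]ethanone | [N-]=[N+]=CC(=O)c1c(C(OC)OC)cc(OCc2ccccc2)c(OCc2ccccc2)c1OCc1ccccc1 | intermediate
19 | 2-diazo-1-[2,3,4-tris(benzyloxy)-6-formylphenyl]ethanone | [N-]=[N+]=CC(=O)c1c(C=O)cc(OCc2ccccc2)c(OCc2ccccc2)c1OCc1ccccc1 | intermediate
20 | 5,6,7-tris(benzyloxy)-2-benzopyrylium-4-olate (carbonyl ylide) | [O-]c1c[o+]cc2cc(OCc3ccccc3)c(OCc3ccccc3)c(OCc3ccccc3)c12 | intermediate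
21 | (2R,3R)-3,5,7-tris(benzyloxy)-2-[2,3,4-tris(benzyloxy)-5-oxo-6,9-dihydro-5H-6,9-epoxybenzo[7]annulen-8-yl]chroman, both bridgehead epimers | O=C1c2c(OCc3ccccc3)c(OCc3ccccc3)c(OCc3ccccc3)cc2C2OC1C=C2[C@H]1Oc2cc(OCc3ccccc3)cc(OCc3ccccc3)c2C[C@H]1OCc1ccccc1 | intermediate
22 | (2R,3R)-3,5,7-tris(benzyloxy)-2-[2,3,4-tris(benzyloxy)-6-hydroxy-5-oxo-5H-benzo[7]annulen-8-yl]chroman | O=c1c(O)cc([C@H]2Oc3cc(OCc4ccccc4)cc(OCc4ccccc4)c3C[C@H]2OCc2ccccc2)cc2cc(OCc3ccccc3)c(OCc3ccccc3)c(OCc3ccccc3)c12 | intermediate
23 | (2R,3R)-2-(2,3,4,6-tetrahydroxy-5-oxo-5H-benzo[7]annulen-8-yl)chroman-3,5,7-triol | O=c1c(O)cc([C@H]2Oc3cc(O)cc(O)c3C[C@H]2O)cc2cc(O)c(O)c(O)c12 | target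

## Step count and weak points

Total: 15 steps. Longest linear sequence: 9 steps (steps 1–6, then 13–15; the branch through steps 7–12 is equally long).

**Step 13 (key step).**
- Most likely failure: the metal carbene is diverted before the ylide forms, by attack on the peri benzyloxy oxygen of C4' followed by a Stevens shift of the benzyl group. The ylide may also self-condense, because an unactivated alkyne traps it slowly. Some addition in the reverse orientation is possible.
- Fallback: generate the same dipole without a carbene, setting out from 19 and returning at 21. Hydrolysis of 19 with dilute aqueous HClO4 in dioxane replaces nitrogen by hydroxyl, and the hydroxymethyl ketone closes onto the ortho formyl group to give the lactol 5,6,7-tris(benzyloxy)-1-hydroxyisochroman-4-one F1. Acetylation (Ac2O, pyridine) gives 1-acetoxy-5,6,7-tris(benzyloxy)isochroman-4-one F2. Heating F2 with 9 and Et3N in acetonitrile eliminates acetic acid to ylide 20, which is trapped to 21. This is the acetoxypyranone route to oxidopyryliums; it allows a high alkyne concentration and excludes all carbene side reactions. The orientation of addition is unchanged, so a minor regioisomer would have to be removed after step 14.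

**Step 12.**
- Most likely failure: protonation of the diazo carbon competes with acetal cleavage, or the diazo carbon adds to the freed ortho formyl group.
- Fallback: carry C9' at the alcohol oxidation level, setting out from 12 and returning at 19. NaBH4 reduction gives [2-bromo-3,4,5-tris(benzyloxy)phenyl]methanol F3. Silylation (t-BuMe2SiCl, imidazole) gives its tert-butyldimethylsilyl ether F4. Bromine–lithium exchange and acylation with 14 give 1-[2,3,4-tris(benzyloxy)-6-(tert-butyldimethylsilyloxymethyl)phenyl]ethanone F5. The same diazo transfer gives 2-diazo-1-[2,3,4-tris(benzyloxy)-6-(tert-butyldimethylsilyloxymethyl)phenyl]ethanone F6. Buffered fluoride (n-Bu4NF, AcOH) frees 2-diazo-1-[2,3,4-tris(benzyloxy)-6-(hydroxymethyl)phenyl]ethanone F7, and MnO2 in CH2Cl2 oxidises the benzylic alcohol to 19 under neutral conditions.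

**Step 4.**
- Most likely failure: the arene attacks the internal epoxide carbon (five-membered closure), the activated epoxide rearranges by hydride shift, or the propargylic aryl ether ionises.
- Fallback: close C4–C4a with an aryl anion instead of an arene, setting out from 4 and 5 and returning at 7. Iodination of 5 (I2, NaHCO3), with separation from the para isomer, gives 3,5-bis(benzyloxy)-2-iodophenol F8. Mitsunobu coupling with 4 gives (2R)-2-[(1R)-1-[3,5-bis(benzyloxy)-2-iodophenoxy]-3-(trimethylsilyl)prop-2-yn-1-yl]oxirane F9. Li2NiBr4 opens the epoxide at the terminal carbon to (2S,3R)-3-[3,5-bis(benzyloxy)-2-iodophenoxy]-1-bromo-5-(trimethylsilyl)pent-4-yn-2-ol F10, which is silylated (Et3SiOTf, 2,6-lutidine) to its triethylsilyl ether F11. Iodine–lithium exchange with n-BuLi at −78 °C and warming effect a Parham cyclisation onto the primary bromide, giving (2R,3R)-5,7-bis(benzyloxy)-3-(triethylsilyloxy)-2-[(trimethylsilyl)ethynyl]chroman F12. AcOH/THF/H2O removes the triethylsilyl group to give 7.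

**Step 2.**
- Most likely failure: the rate difference between the enantiomers of 3 is too small, because the alkynyl group is slim. This would erode the enantiomeric purity of an epoxy alcohol collected as the product of the resolution.
- Fallback: resolve first and epoxidise second, setting out from 3 and returning at 4. A resolution with D-(−)-diisopropyl tartrate, Ti(OiPr)4 and t-BuOOH, run past half conversion, consumes the (S)-enantiomer and leaves (R)-5-(trimethylsilyl)pent-1-en-4-yn-3-ol F13 in high enantiomeric purity. F13 is then epoxidised to completion with the matched L-(+)-tartrate catalyst to give 4.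

**Step 15.**
- Most likely failure: the tropolone ring is saturated, or the C2–O1 bond is hydrogenolysed, in competition with cleavage of the six benzyl ethers.
- Fallback: Lewis-acid debenzylation from 22 directly to 23 with BCl3 and pentamethylbenzene as cation scavenger in CH2Cl2 at −78 °C. The scavenger keeps benzyl cations away from ring A, and the low temperature protects C2. No new compound is involved.

## Further compounds

F1 | step 13 | 5,6,7-tris(benzyloxy)-1-hydroxyisochroman-4-one | O=C1COC(O)c2cc(OCc3ccccc3)c(OCc3ccccc3)c(OCc3ccccc3)c12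
F2 | step 13 | 1-acetoxy-5,6,7-tris(benzyloxy)isochroman-4-one | CC(=O)OC1OCC(=O)c2c1cc(OCc1ccccc1)c(OCc1ccccc1)c2OCc1ccccc1
F3 | step 12 | [2-bromo-3,4,5-tris(benzyloxy)phenyl]methanol | OCc1cc(OCc2ccccc2)c(OCc2ccccc2)c(OCc2ccccc2)c1Br
F4 | step 12 | [2-bromo-3,4,5-tris(benzyloxy)benzyloxy](tert-butyl)dimethylsilane | CC(C)(C)[Si](C)(C)OCc1cc(OCc2ccccc2)c(OCc2ccccc2)c(OCc2ccccc2)c1Br
F5 | step 12 | 1-[2,3,4-tris(benzyloxy)-6-(tert-butyldimethylsilyloxymethyl)phenyl]ethanone | CC(=O)c1c(CO[Si](C)(C)C(C)(C)C)cc(OCc2ccccc2)c(OCc2ccccc2)c1OCc1ccccc1
F6 | step 12 | 2-diazo-1-[2,3,4-tris(benzyloxy)-6-(tert-butyldimethylsilyloxymethyl)phenyl]ethanone | [N-]=[N+]=CC(=O)c1c(CO[Si](C)(C)C(C)(C)C)cc(OCc2ccccc2)c(OCc2ccccc2)c1OCc1ccccc1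
F7 | step 12 | 2-diazo-1-[2,3,4-tris(benzyloxy)-6-(hydroxymethyl)phenyl]ethanone | [N-]=[N+]=CC(=O)c1c(CO)cc(OCc2ccccc2)c(OCc2ccccc2)c1OCc1ccccc1
F8 | step 4 | 3,5-bis(benzyloxy)-2-iodophenol | Oc1cc(OCc2ccccc2)cc(OCc2ccccc2)c1I
F9 | step 4 | (2R)-2-[(1R)-1-[3,5-bis(benzyloxy)-2-iodophenoxy]-3-(trimethylsilyl)prop-2-yn-1-yl]oxirane | C[Si](C)(C)C#C[C@@H](Oc1cc(OCc2ccccc2)cc(OCc2ccccc2)c1I)[C@H]1CO1
F10 | step 4 | (2S,3R)-3-[3,5-bis(benzyloxy)-2-iodophenoxy]-1-bromo-5-(trimethylsilyl)pent-4-yn-2-ol | C[Si](C)(C)C#C[C@@H](Oc1cc(OCc2ccccc2)cc(OCc2ccccc2)c1I)[C@H](O)CBr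
F11 | step 4 | triethylsilyl ether of (2S,3R)-3-[3,5-bis(benzyloxy)-2-iodophenoxy]-1-bromo-5-(trimethylsilyl)pent-4-yn-2-ol | C[Si](C)(C)C#C[C@@H](Oc1cc(OCc2ccccc2)cc(OCc2ccccc2)c1I)[C@H](O[Si](CC)(CC)CC)CBr
F12 | step 4 | (2R,3R)-5,7-bis(benzyloxy)-3-(triethylsilyloxy)-2-[(trimethylsilyl)ethynyl]chroman | C[Si](C)(C)C#C[C@H]1Oc2cc(OCc3ccccc3)cc(OCc3ccccc3)c2C[C@H]1O[Si](CC)(CC)CC
F13 | step 2 | (R)-5-(trimethylsilyl)pent-1-en-4-yn-3-ol | C=C[C@@H](O)C#C[Si](C)(C)C
F0 | step 15 | none | none
A1 | alternative 1 | C2-configured 2-[2,3,4,6-tetrakis(benzyloxy)-5-oxo-5H-benzo[7]annulen-8-yl]-5,7-bis(benzyloxy)-2H-chromene-3-carbaldehyde | O=CC1=Cc2c(OCc3ccccc3)cc(OCc3ccccc3)cc2O[C@@H]1C1=Cc2cc(OCc3ccccc3)c(OCc3ccccc3)c(OCc3ccccc3)c2C(=O)C(OCc2ccccc2)=C1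
A2 | alternative 1 | 4,6-bis(benzyloxy)-2-hydroxybenzaldehyde | O=Cc1c(O)cc(OCc2ccccc2)cc1OCc1ccccc1
A3 | alternative 1 | (E)-3-[2,3,4,6-tetrakis(benzyloxy)-5-oxo-5H-benzo[7]annulen-8-yl]prop-2-enal | O=C/C=C/C1=Cc2cc(OCc3ccccc3)c(OCc3ccccc3)c(OCc3ccccc3)c2C(=O)C(OCc2ccccc2)=C1
A4 | alternative 2 | 2,3,4-tris(benzyloxy)-6-(triethylsilyloxy)-8-[(2R,3R)-3,5,7-tris(benzyloxy)chroman-2-yl]-6,9-dihydro-5H-benzo[7]annulen-5-one | O=C1c2c(OCc3ccccc3)c(OCc3ccccc3)c(OCc3ccccc3)cc2CC([C@H]2Oc3cc(OCc4ccccc4)cc(OCc4ccccc4)c3C[C@H]2OCc2ccccc2)=CC1O[Si](CC)(CC)CC
A5 | alternative 2 | 1-[2,3,4-tris(benzyloxy)-6-[2-[(2R,3R)-3,5,7-tris(benzyloxy)chroman-2-yl]prop-2-en-1-yl]phenyl]-2-(triethylsilyloxy)but-3-en-1-one | C=CC(O[Si](CC)(CC)CC)C(=O)c1c(OCc2ccccc2)c(OCc2ccccc2)c(OCc2ccccc2)cc1CC(=C)[C@H]1Oc2cc(OCc3ccccc3)cc(OCc3ccccc3)c2C[C@H]1OCc1ccccc1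
A6 | alternative 3 | 2,3,4-tris(benzyloxy)-6-chloro-8-[(2R,3R)-3,5,7-tris(benzyloxy)chroman-2-yl]-5H-benzo[7]annulen-5-one | O=C1C(Cl)=CC([C@H]2Oc3cc(OCc4ccccc4)cc(OCc4ccccc4)c3C[C@H]2OCc2ccccc2)=Cc2cc(OCc3ccccc3)c(OCc3ccccc3)c(OCc3ccccc3)c21
A7 | alternative 3 | (2R,3R)-3,5,7-tris(benzyloxy)-2-[5,6,7-tris(benzyloxy)-4-methoxynaphthalen-2-yl]chroman | COc1cc([C@H]2Oc3cc(OCc4ccccc4)cc(OCc4ccccc4)c3C[C@H]2OCc2ccccc2)cc2cc(OCc3ccccc3)c(OCc3ccccc3)c(OCc3ccccc3)c12
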